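The route rests on cutting C3–C4 in ring A and C9–C10 in ring B. Each 4-bromobutenolide is a masked tetronic acid in which that bond joins the α-carbon of an acyl group on the lactone oxygen to a carboxyl carbon on the spiro carbon (C5, C6) of the cyclobutane. One base treatment of 14 therefore forms both bonds and closes both lactones (two-directional Lacey–Dieckmann). Precursor 14 is a dimethyl cyclobutane-1,2-dicarboxylate with trans tertiary oxygens, one carrying a hexanoate and the other a 3-oxohexanoate. It already holds both ring bromines, set early on a photopyrone-derived β-lactone that also fixes the trans relation of the oxygens.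

Key step: step 10

Remark on the chemistry: the two cyclobutane bromines are installed before the key step and ride through it as spectators. Once the spiro butenolides exist, the substituent on C4 (C10) lies under the face each bromine must occupy (trans to the neighbouring lactone oxygen), so bromine addition after the annulation should give the other trans-dibromide. A saturated ring also keeps the thermally labile 3,4-dioxygenated cyclobutene out of every ring-opened intermediate.

Numbering used for the dispiro compounds: O1, C2(=O), C3, C4, C5 (spiro), C6 (spiro), O7, C8(=O), C9, C10, C11 (on C6), C12 (on C5).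

Step 1
Reactants: 1 mucic acid (galactaric acid)
Product: 2 3-acetoxy-2-oxo-2H-pyran-6-carboxylic acid
Conditions: Ac2O (6 equiv), pyridine (0.2 equiv), 90 °C
Reagents that add atoms: acetic anhydride CC(=O)OC(C)=O
Why: Dehydrative cyclisation of the aldaric acid (acetylation, lactonisation and two β-eliminations of acetic acid) gives the 3-acyloxy-2-pyranone, a known conversion of galactaric acid; all four stereocentres are erased.

Step 2
Reactants: 2 3-acetoxy-2-oxo-2H-pyran-6-carboxylic acid
Product: 3 methyl 3-hydroxy-2-oxo-2H-pyran-6-carboxylate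
Conditions: MeOH, H2SO4 (cat.), reflux
Reagents that add atoms: methanol CO
Why: Fischer esterification of the acid, with acid-catalysed transesterification of the enol acetate to methyl acetate, frees the enolic 3-hydroxyl.

Step 3
Reactants: 3 methyl 3-hydroxy-2-oxo-2H-pyran-6-carboxylate; 4 hexanoyl chloride
Product: 5 methyl 3-(hexanoyloxy)-2-oxo-2H-pyran-6-carboxylate
Conditions: Et3N (1.2 equiv), CH2Cl2, 0 °C
Reagents that add atoms: none
Why: O-acylation (esterification) of the acidic enolic hydroxyl with the acid chloride puts the future ring-A acyl chain on oxygen before any stereocentre exists.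

Step 4
Reactants: 5 methyl 3-(hexanoyloxy)-2-oxo-2H-pyran-6-carboxylate
Product: 6 methyl 4-(hexanoyloxy)-3-oxo-2-oxabicyclo[2.2.0]hex-5-ene-1-carboxylate (racemic)
Conditions: hν (300 nm), degassed CH2Cl2 (0.01 M), −10 °C
Reagents that add atoms: none
Why: Photochemical disrotatory 4π-electrocyclisation of the 2-pyranone (photopyrone reaction) joins pyranone C3 to C6; the obligatory cis fusion places the lactone oxygen on C1 and the lactone carbonyl on C4 on one face, so the hexanoyloxy oxygen and the lactone oxygen are trans, which is the relative configuration of the two future spiro centres (racemic at this point).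

Step 5
Reactants: 6 methyl 4-(hexanoyloxy)-3-oxo-2-oxabicyclo[2.2.0]hex-5-ene-1-carboxylate (racemic)
Product: 7 methyl (1R,4R)-4-(hexanoyloxy)-3-oxo-2-oxabicyclo[2.2.0]hex-5-ene-1-carboxylate
Conditions: preparative SFC, amylose tris(3,5-dimethylphenylcarbamate) phase, CO2/i-PrOH, 30 °C
Reagents that add atoms: none
Why: Resolution of the racemate by chromatography on a polysaccharide chiral stationary phase (no bond is made); the (1R,4R) antipode, which fixes the absolute configuration of both spiro centres, is to be assigned by anomalous-dispersion X-ray analysis of dibromide 8.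

Step 6
Reactants: 7 methyl (1R,4R)-4-(hexanoyloxy)-3-oxo-2-oxabicyclo[2.2.0]hex-5-ene-1-carboxylate
Product: 8 methyl (1R,4R,5R,6R)-5,6-dibromo-4-(hexanoyloxy)-3-oxo-2-oxabicyclo[2.2.0]hexane-1-carboxylate
Conditions: Br2 (1.05 equiv), CH2Cl2, −40 → 0 °C, dark
Reagents that add atoms: bromine BrBr
Why: Electrophilic anti-addition of bromine: the bromonium forms on the open exo face and bromide should open it at C5 from the endo side, over the π-face of the lactone carbonyl and anti to the vicinal C4–O bond rather than syn to the ring oxygen at C6 (dipolar control, which disfavours nucleophilic entry syn to a vicinal C–O bond), setting C5 (Br endo) and C6 (Br exo) with each bromine trans to the oxygen on the adjacent bridgehead.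

Step 7
Reactants: 8 methyl (1R,4R,5R,6R)-5,6-dibromo-4-(hexanoyloxy)-3-oxo-2-oxabicyclo[2.2.0]hexane-1-carboxylate
Product: 9 dimethyl (1R,2R,3R,4R)-3,4-dibromo-1-(hexanoyloxy)-2-hydroxycyclobutane-1,2-dicarboxylate
Conditions: MeOH, camphorsulfonic acid (0.2 equiv), 0 → 20 °C
Reagents that add atoms: methanol CO
Why: Acid-catalysed acyl–oxygen methanolysis of the strained β-lactone (alkyl–oxygen cleavage is impossible at the quaternary, ester-bearing C1); because no alkoxide is formed, neither retro-aldol cleavage of the four-membered ring nor epoxide closure onto the trans-vicinal bromide can start, and all four stereocentres are kept.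

Step 8
Reactants: 10 Meldrum's acid (2,2-dimethyl-1,3-dioxane-4,6-dione); 11 butanoyl chloride
Product: 12 5-(1-hydroxybutylidene)-2,2-dimethyl-1,3-dioxane-4,6-dione
Conditions: pyridine (2 equiv), CH2Cl2, 0 → 20 °C; 1 M HCl wash
Reagents that add atoms: none
Why: C-acylation of the Meldrum's acid enolate (Oikawa–Yonemitsu acylation) gives the storable acylketene precursor.

Step 9
Reactants: 9 dimethyl (1R,2R,3R,4R)-3,4-dibromo-1-(hexanoyloxy)-2-hydroxycyclobutane-1,2-dicarboxylate; 12 5-(1-hydroxybutylidene)-2,2-dimethyl-1,3-dioxane-4,6-dione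
Product: 14 dimethyl (1R,2R,3R,4R)-3,4-dibromo-1-(hexanoyloxy)-2-[(3-oxohexanoyl)oxy]cyclobutane-1,2-dicarboxylate, via butanoylketene 13 (not isolated)
Conditions: toluene, 80 °C, slow addition of 12 (3 equiv)
Reagents that add atoms: none
Why: Thermal loss of acetone and CO2 from the acyl Meldrum's acid gives butanoylketene, which adds the hindered tertiary alcohol under neutral conditions (acylketene acylation, the usual entry to Lacey–Dieckmann substrates from tertiary α-hydroxy esters); the saturated dibromide tolerates the heating and no base is present.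

Step 10
Reactants: 14 dimethyl (1R,2R,3R,4R)-3,4-dibromo-1-(hexanoyloxy)-2-[(3-oxohexanoyl)oxy]cyclobutane-1,2-dicarboxylate
Product: 16 (5S,6S,11R,12R)-11,12-dibromo-9-butanoyl-3-butyl-4,10-dihydroxy-1,7-dioxadispiro[4.0.4.2]dodeca-3,9-diene-2,8-dione, via ring-A tetronic acid keto ester 15 (not isolated)
Conditions: LiN(SiMe3)2 (5 equiv), THF, −78 °C, then 0 °C; 1 M HCl, 0 °C
Reagents that add atoms: none
Why: Double Lacey–Dieckmann (intramolecular Claisen) condensation: the amide base gives the hexanoate enolate, which attacks the methyl ester on its own ring carbon at −78 °C and expels methoxide, and the chelated β-keto ester enolate does the same on warming; each tetronate is deprotonated as it forms, which makes both closures irreversible. The closest precedents are the Dieckmann cyclisation of O-acyl α-hydroxy esters to 3-alkyltetronic acids and the Lacey–Dieckmann cyclisation of their β-keto esters to 3-acyltetronic acids. Ring A and ring B each close in the 5-exo-trig mode. No stereocentre is formed, and C5, C6, C11 and C12 are carried unchanged from 14 because no bond to them is broken. The step needs C-acylation at the geminal ester in preference to 6-exo attack on the vicinal ester, to acyl transfer that would free a tertiary alkoxide, and to any reaction at C–Br. This is secured by the 1,5-relation of each enolate carbon to its geminal ester, the trans oxygens that hold the two acyl arms on opposite faces, the low temperature and non-nucleophilic base, and a trans-dibromide that has no anti-periplanar H/Br pair for E2 and sits on neopentyl-type cyclobutyl carbons that resist SN2.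

Step 11
Reactants: 16 (5S,6S,11R,12R)-11,12-dibromo-9-butanoyl-3-butyl-4,10-dihydroxy-1,7-dioxadispiro[4.0.4.2]dodeca-3,9-diene-2,8-dione
Product: 17 (5S,6S,11R,12R)-4,10,11,12-tetrabromo-9-butanoyl-3-butyl-1,7-dioxadispiro[4.0.4.2]dodeca-3,9-diene-2,8-dione
Conditions: (COBr)2 (3 equiv), DMF (0.3 equiv), CH2Cl2, 0 → 20 °C
Reagents that add atoms: oxalyl bromide O=C(Br)C(Br)=O
Why: Vilsmeier-type deoxybromination of vinylogous acids: each tetronic acid enol is O-activated by the bromoiminium salt and bromide adds and eliminates at C4 and C10, as known for tetronic acids and for cyclic 2-acyl-1,3-diones, which give the ring vinyl halide.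

Step 12
Reactants: 17 (5S,6S,11R,12R)-4,10,11,12-tetrabromo-9-butanoyl-3-butyl-1,7-dioxadispiro[4.0.4.2]dodeca-3,9-diene-2,8-dione
Product: 18 (5S,6S,11R,12R)-4,10,11,12-tetrabromo-3-butyl-9-[(1R)-1-hydroxybutyl]-1,7-dioxadispiro[4.0.4.2]dodeca-3,9-diene-2,8-dione
Conditions: (S)-1-methyl-3,3-diphenyltetrahydro-1H,3H-pyrrolo[1,2-c][1,3,2]oxazaborole (0.5 equiv), catecholborane (2 equiv), toluene, −78 → −40 °C
Reagents that add atoms: none
Why: Corey–Bakshi–Shibata reduction: the ketone binds the oxazaborolidine boron anti to the large 2,2-disubstituted butenolide so that, as with aryl alkyl ketones and the (S)-catalyst, hydride delivery should give the (R)-carbinol; the hindered, fully substituted C10 disfavours conjugate reduction.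

Step 13
Reactants: 18 (5S,6S,11R,12R)-4,10,11,12-tetrabromo-3-butyl-9-[(1R)-1-hydroxybutyl]-1,7-dioxadispiro[4.0.4.2]dodeca-3,9-diene-2,8-dione
Product: 19 (1R)-1-[(5S,6S,11R,12R)-4,10,11,12-tetrabromo-3-butyl-2,8-dioxo-1,7-dioxadispiro[4.0.4.2]dodeca-3,9-dien-9-yl]butyl acetate (CNP0268004.1)
Conditions: Ac2O, pyridine, 4-(dimethylamino)pyridine (cat.), CH2Cl2, 0 °C
Reagents that add atoms: acetic anhydride CC(=O)OC(C)=O
Why: Nucleophile-catalysed O-acetylation of the secondary allylic alcohol (esterification) touches no stereocentre and gives the target.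

Compound list
1 | mucic acid (galactaric acid) | OC(=O)[C@H](O)[C@@H](O)[C@@H](O)[C@H](O)C(=O)O | starting material
2 | 3-acetoxy-2-oxo-2H-pyran-6-carboxylic acid | CC(=O)OC1=CC=C(C(=O)O)OC1=O | intermediate
3 | methyl 3-hydroxy-2-oxo-2H-pyran-6-carboxylate | COC(=O)C1=CC=C(O)C(=O)O1 | intermediate
4 | hexanoyl chloride | CCCCCC(Cl)=O | starting material
5 | methyl 3-(hexanoyloxy)-2-oxo-2H-pyran-6-carboxylate | CCCCCC(=O)OC1=CC=C(C(=O)OC)OC1=O | intermediate
6 | methyl 4-(hexanoyloxy)-3-oxo-2-oxabicyclo[2.2.0]hex-5-ene-1-carboxylate, racemic (cis ring fusion is the only possible one) | COC(=O)C12OC(=O)C1(OC(=O)CCCCC)C=C2 | intermediate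
7 | methyl (1R,4R)-4-(hexanoyloxy)-3-oxo-2-oxabicyclo[2.2.0]hex-5-ene-1-carboxylate | COC(=O)[C@]12OC(=O)[C@@]1(OC(=O)CCCCC)C=C2 | intermediate
8 | methyl (1R,4R,5R,6R)-5,6-dibromo-4-(hexanoyloxy)-3-oxo-2-oxabicyclo[2.2.0]hexane-1-carboxylate (5-Br endo, 6-Br exo) | COC(=O)[C@]12OC(=O)[C@@]1(OC(=O)CCCCC)[C@@H](Br)[C@@H]2Br | intermediate
9 | dimethyl (1R,2R,3R,4R)-3,4-dibromo-1-(hexanoyloxy)-2-hydroxycyclobutane-1,2-dicarboxylate (oxygens trans; each bromine trans to the oxygen and cis to the ester on the neighbouring carbon) | COC(=O)[C@@]1(OC(=O)CCCCC)[C@@H](Br)[C@H](Br)[C@]1(O)C(=O)OC | intermediate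
10 | Meldrum's acid (2,2-dimethyl-1,3-dioxane-4,6-dione) | CC1(C)OC(=O)CC(=O)O1 | starting material
11 | butanoyl chloride | CCCC(Cl)=O | starting material
12 | 5-(1-hydroxybutylidene)-2,2-dimethyl-1,3-dioxane-4,6-dione | CCCC(O)=C1C(=O)OC(C)(C)OC1=O | intermediate
13 | butanoylketene (3-oxohex-1-en-1-one), not isolated | CCCC(=O)C=C=O | intermediate
14 | dimethyl (1R,2R,3R,4R)-3,4-dibromo-1-(hexanoyloxy)-2-[(3-oxohexanoyl)oxy]cyclobutane-1,2-dicarboxylate (precursor of the key step) | COC(=O)[C@@]1(OC(=O)CCCCC)[C@@H](Br)[C@H](Br)[C@]1(OC(=O)CC(=O)CCC)C(=O)OC | intermediate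
15 | ring-A tetronic acid keto ester, not isolated: 3-butyltetronic acid spiro-fused at the former C1, the former C2 still carrying CO2Me and the 3-oxohexanoate | CCCCC1=C(O)[C@@]2(OC1=O)[C@@H](Br)[C@H](Br)[C@]2(OC(=O)CC(=O)CCC)C(=O)OC | intermediate
16 | (5S,6S,11R,12R)-11,12-dibromo-9-butanoyl-3-butyl-4,10-dihydroxy-1,7-dioxadispiro[4.0.4.2]dodeca-3,9-diene-2,8-dione (product of the key step) | CCCCC1=C(O)[C@@]2(OC1=O)[C@@H](Br)[C@H](Br)[C@@]21OC(=O)C(C(=O)CCC)=C1O | intermediate
17 | (5S,6S,11R,12R)-4,10,11,12-tetrabromo-9-butanoyl-3-butyl-1,7-dioxadispiro[4.0.4.2]dodeca-3,9-diene-2,8-dione | CCCCC1=C(Br)[C@@]2(OC1=O)[C@@H](Br)[C@H](Br)[C@@]21OC(=O)C(C(=O)CCC)=C1Br | intermediate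
18 | (5S,6S,11R,12R)-4,10,11,12-tetrabromo-3-butyl-9-[(1R)-1-hydroxybutyl]-1,7-dioxadispiro[4.0.4.2]dodeca-3,9-diene-2,8-dione | CCCCC1=C(Br)[C@@]2(OC1=O)[C@@H](Br)[C@H](Br)[C@@]21OC(=O)C([C@@H](CCC)O)=C1Br | intermediate
19 | (1R)-1-[(5S,6S,11R,12R)-4,10,11,12-tetrabromo-3-butyl-2,8-dioxo-1,7-dioxadispiro[4.0.4.2]dodeca-3,9-dien-9-yl]butyl acetate | CCCCC1=C(Br)[C@@]2(OC1=O)[C@@H](Br)[C@H](Br)[C@@]21OC(=O)C([C@@H](CCC)OC(C)=O)=C1Br | target

Total step count: 13
Longest linear sequence: 12 (steps 1–7 and 9–13; step 8 is a one-step side branch)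

Steps most likely to fail

Step 10. Acyl transfer from a tertiary oxygen may free an alkoxide, which would cleave the cyclobutane by retro-aldol fragmentation or close an epoxide onto the trans bromide; enolate attack on the vicinal ester may also outrun the slower second closure. The fallback sets out from 14 and returns at 16: the two closures are separated and the hexanoate is enolised without an amide base. Bu4NF in THF at 0 °C enolises only the β-keto ester and closes ring B, giving the ring-B 3-butanoyltetronic acid hexanoate ester F1. A titanium-mediated soft-enolisation Dieckmann condensation (TiCl4, Bu3N, CH2Cl2, −78 → 0 °C) then closes ring A to give 16.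

Step 6. The bromonium may be opened at C6 instead of C5 (steric instead of dipolar control), which would place both bromines syn to the vicinal oxygens. The fallback sets out from 7 and returns at 9: the bromination is moved to the ring-opened diester, where the oxygen side is made the bulkier one. Acid methanolysis of 7 (MeOH, camphorsulfonic acid, −10 °C) gives the cyclobutene hydroxy diester F2, handled below 0 °C because its cyclobutene can open electrocyclically. Silylation (t-BuMe2SiOTf, 2,6-lutidine, CH2Cl2, −78 → −20 °C) gives the silyl ether F3. With Br2 (CH2Cl2, −40 °C) the bromonium should form on the face away from the silyl ether, and bromide can then only enter at the carbon next to C1, past the methyl ester and anti to the hexanoyloxy oxygen, giving the dibromo silyl ether F4. HF·pyridine (THF, 0 °C) returns 9.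

Step 12. Enantioface discrimination at the crowded ketone may be poor, or hydride may add to C10 with loss of the vinylic bromide. The fallback sets out from 17 and returns at 19: the ketone is reduced without stereocontrol and an enzyme makes the choice. Luche reduction (NaBH4, CeCl3·7H2O, MeOH, −78 °C) gives 18 together with its (1S)-epimer F5. Lipase-catalysed acetylation (Burkholderia cepacia lipase, vinyl acetate, t-BuOMe, 30 °C) should acetylate only the (R)-carbinol (Kazlauskas rule) and so give 19 directly; the unreacted epimer is separated and can be re-oxidised to 17 with MnO2.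

Further compounds
F1 | step 10 | ring-B tetronic acid hexanoate ester: 3-butanoyltetronic acid spiro-fused at the former C2, the former C1 still carrying CO2Me and the hexanoate | COC(=O)[C@@]1(OC(=O)CCCCC)[C@@H](Br)[C@H](Br)[C@@]12OC(=O)C(C(=O)CCC)=C2O
F2 | step 6 | dimethyl (1R,2R)-1-(hexanoyloxy)-2-hydroxycyclobut-3-ene-1,2-dicarboxylate | COC(=O)[C@@]1(OC(=O)CCCCC)C=C[C@]1(O)C(=O)OC
F3 | step 6 | dimethyl (1R,2R)-2-[(tert-butyldimethylsilyl)oxy]-1-(hexanoyloxy)cyclobut-3-ene-1,2-dicarboxylate | COC(=O)[C@@]1(OC(=O)CCCCC)C=C[C@]1(O[Si](C)(C)C(C)(C)C)C(=O)OC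
F4 | step 6 | dimethyl (1R,2R,3R,4R)-3,4-dibromo-2-[(tert-butyldimethylsilyl)oxy]-1-(hexanoyloxy)cyclobutane-1,2-dicarboxylate | COC(=O)[C@@]1(OC(=O)CCCCC)[C@@H](Br)[C@H](Br)[C@]1(O[Si](C)(C)C(C)(C)C)C(=O)OC
F5 | step 12 | (5S,6S,11R,12R)-4,10,11,12-tetrabromo-3-butyl-9-[(1S)-1-hydroxybutyl]-1,7-dioxadispiro[4.0.4.2]dodeca-3,9-diene-2,8-dione | CCCCC1=C(Br)[C@@]2(OC1=O)[C@@H](Br)[C@H](Br)[C@@]21OC(=O)C([C@H](CCC)O)=C1Br
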